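The route rests on disconnecting the C9–C10 bond of ring B. Ring A is read as a para-cresol: the C3 oxygen and the methyl-bearing C10 are para across ring A, so C10 can act as the carbon nucleophile of a phenoxide. In one operation an iridium-catalysed allylic dearomatization closes ring B, creates the quaternary C10 and the C9 stereocentre, and leaves the C11=C12 vinyl group, the C3 carbonyl, the C4 ester and the C8 oxygen in place. The precursor is a methyl salicylate whose meta side chain (C6–C9, C11, C12) carries an (S)-silyloxy group at C8 and an (E)-allylic methyl carbonate.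

Key step: step 9

Remarks before the steps:
- Andrographolide numbering is used (C1–C10 decalin, C11–C16 side chain and lactone, C17 exocyclic methylene, C18 methyl and C19 CH2O on C4, C20 methyl on C10). α/β are the actual faces in the usual drawing: C20, C19, O3 and the C9 side chain are α; H-5, H-9 and C18 are β.
- Assumption (sense of induction in step 9): the (Ra,R,R) enantiomer of the phosphoramidite is taken as the one that gives the (9S) centre (H-9 β) and is matched with the (8S) silyloxy centre. If the opposite sense is found, the enantiomeric ligand is used and nothing else changes.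
- Design choices: the phenol is masked as an allyl ether only for the carbanion steps and freed before the carbonate is introduced. The allylic carbonate is installed by cross-metathesis, so no hydride has to distinguish two esters.

Step 1
Reactants: 1 methyl 2-hydroxy-6-methylbenzoate
Product: 2 methyl 3-bromo-6-hydroxy-2-methylbenzoate
Conditions: NBS, MeCN, 0 °C → rt
Reagents that add atoms: N-bromosuccinimide, O=C1CCC(=O)N1Br
Why: Electrophilic aromatic bromination in which the hydroxyl group should direct the halogen to its para position (the future C10), which is also activated by the adjacent methyl group.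

Step 2
Reactants: 2 methyl 3-bromo-6-hydroxy-2-methylbenzoate
Product: 3 methyl 6-hydroxy-2,3-dimethylbenzoate
Conditions: (MeBO)3, PdCl2(dppf) (cat.), K2CO3, 1,4-dioxane/H2O, 100 °C
Reagents that add atoms: trimethylboroxine, CB1OB(C)OB(C)O1
Why: Suzuki–Miyaura methylation of the aryl bromide installs the future C20 methyl, and the doubly ortho-substituted ester should resist the aqueous base.

Step 3
Reactants: 3 methyl 6-hydroxy-2,3-dimethylbenzoate
Product: 4 methyl 2,3-dimethyl-6-(prop-2-en-1-yloxy)benzoate
Conditions: allyl bromide, K2CO3, DMF, rt → 50 °C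
Reagents that add atoms: allyl bromide, C=CCBr
Why: Williamson ether synthesis masks the acidic phenol before carbanion chemistry with a group that can later be removed without acid or fluoride.

Step 4
Reactants: 4 methyl 2,3-dimethyl-6-(prop-2-en-1-yloxy)benzoate; 5 (S)-epichlorohydrin
Product: 7 methyl 2-[(3S)-4-chloro-3-hydroxybutyl]-3-methyl-6-(prop-2-en-1-yloxy)benzoate, via benzylic lithium species 6 (not isolated)
Conditions: LiN(i-Pr)2, THF, −78 °C; then 5 (excess), −78 → −30 °C; AcOH, −78 °C
Reagents that add atoms: none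
Why: Lateral lithiation of the ortho-toluate (only the methyl ortho to the ester is acidified) followed by SN2 opening of the oxirane at its CH2 terminus forms C6–C7, and the stereocentre of 5 is not touched and becomes C8 (S).

Step 5
Reactants: 7 methyl 2-[(3S)-4-chloro-3-hydroxybutyl]-3-methyl-6-(prop-2-en-1-yloxy)benzoate
Product: 9 methyl 2-[(3S)-3-hydroxypent-4-en-1-yl]-3-methyl-6-(prop-2-en-1-yloxy)benzoate, via terminal epoxide 8 (not isolated)
Conditions: Me3S+ I−, n-BuLi, THF, −10 °C → rt
Reagents that add atoms: trimethylsulfonium iodide, C[S+](C)C.[I-]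
Why: Excess dimethylsulfonium methylide first closes the chlorohydrin to the epoxide, then opens it at the terminal carbon, and the sulfonium betaine eliminates Me2S (Corey–Chaykovsky-type ylide chemistry, epoxide-to-allylic-alcohol homologation), which gives the vinyl carbinol without touching C8.

Step 6
Reactants: 9 methyl 2-[(3S)-3-hydroxypent-4-en-1-yl]-3-methyl-6-(prop-2-en-1-yloxy)benzoate
Product: 10 methyl 2-[(3S)-3-(tert-butyldimethylsilyloxy)pent-4-en-1-yl]-3-methyl-6-(prop-2-en-1-yloxy)benzoate
Conditions: TBSCl, imidazole, DMF, rt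
Reagents that add atoms: tert-butyldimethylsilyl chloride, CC(C)(C)[Si](C)(C)Cl
Why: Standard silylation of the secondary allylic alcohol gives a bulky, non-leaving C8 substituent that later serves as the equatorial anchor of the ring closure.

Step 7
Reactants: 10 methyl 2-[(3S)-3-(tert-butyldimethylsilyloxy)pent-4-en-1-yl]-3-methyl-6-(prop-2-en-1-yloxy)benzoate
Product: 11 methyl 2-[(3S)-3-(tert-butyldimethylsilyloxy)pent-4-en-1-yl]-6-hydroxy-3-methylbenzoate
Conditions: Pd(PPh3)4 (cat.), morpholine, THF, rt
Reagents that add atoms: none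
Why: Tsuji–Trost-type deallylation in which zerovalent palladium ionizes the aryl allyl ether and morpholine traps the allyl unit, while the allylic silyl ether is not ionized.

Step 8
Reactants: 11 methyl 2-[(3S)-3-(tert-butyldimethylsilyloxy)pent-4-en-1-yl]-6-hydroxy-3-methylbenzoate; 12 allyl methyl carbonate
Product: 13 methyl 2-[(3S,4E)-3-(tert-butyldimethylsilyloxy)-6-(methoxycarbonyloxy)hex-4-en-1-yl]-6-hydroxy-3-methylbenzoate
Conditions: 12 (4 equiv), RuCl2(H2IMes)(=CH-C6H4-2-O-i-Pr) (second-generation Hoveyda–Grubbs catalyst, 5 mol%), CH2Cl2, 40 °C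
Reagents that add atoms: none
Why: Olefin cross-metathesis replaces the terminal CH2 of the vinyl group by the C11–C12 carbonate unit, the (E)-alkene is expected as the thermodynamic product, and free phenol and esters are tolerated.

Step 9
Reactants: 13 methyl 2-[(3S,4E)-3-(tert-butyldimethylsilyloxy)-6-(methoxycarbonyloxy)hex-4-en-1-yl]-6-hydroxy-3-methylbenzoate
Product: 14 methyl (4aS,5S,6S)-6-(tert-butyldimethylsilyloxy)-5-ethenyl-4a-methyl-2-oxo-2,4a,5,6,7,8-hexahydronaphthalene-1-carboxylate
Conditions: [Ir(cod)Cl]2 (4 mol%), (Ra,R,R)-BINOL-derived N,N-bis(1-phenylethyl)phosphoramidite (8 mol%), pre-activated with n-PrNH2 (THF, 50 °C, then evaporated); Cs2CO3, THF (0.02 M), 50 °C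
Reagents that add atoms: none
Why: The cyclometalated iridium phosphoramidite complex ionizes the allylic carbonate (CO2 and methoxide leave, which makes the step irreversible) to an electrophilic η3-allyl species, and the caesium phenoxide of ring A attacks it, anti to the metal, through its para carbon C10 at the substituted allyl terminus C9. The closest known reaction type is the iridium-catalysed intramolecular asymmetric allylic dearomatization of phenols, an outer-sphere C-allylation of a phenoxide that gives a cyclohexadienone with a quaternary carbon. Ring B is closed in a 6-exo mode (C10 onto C9, the C11=C12 vinyl group staying outside the ring), since attack at C12 or by the phenoxide oxygen would require medium rings. C9 is set by the ligand, which fixes the face of the allyl unit that is attacked and is matched with the (S)-silyloxy centre at C8; C10 follows from a chair-like transition state with the vinyl and silyloxy groups both equatorial, which places the C10 methyl cis to the vinyl group. The step needs bonding at C10 (para) and not at C4 (ortho), both being six-ring closures: C4 is flanked on both sides and bonding there would twist the chelated ester out of conjugation and give the less stable linearly conjugated dienone, whereas bonding at the methyl-bearing C10 keeps the O3–C3–C4–ester system conjugated and gives the cross-conjugated dienone; high dilution suppresses intermolecular O-allylation.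

Step 10
Reactants: 14 methyl (4aS,5S,6S)-6-(tert-butyldimethylsilyloxy)-5-ethenyl-4a-methyl-2-oxo-2,4a,5,6,7,8-hexahydronaphthalene-1-carboxylate
Product: 15 methyl (4aS,5S,6S)-6-(tert-butyldimethylsilyloxy)-5-ethenyl-4a-methyl-2-oxo-2,3,4,4a,5,6,7,8-octahydronaphthalene-1-carboxylate
Conditions: [(Ph3P)CuH]6 (0.4 equiv), toluene, H2O (2 equiv), 0 °C → rt
Reagents that add atoms: none
Why: Conjugate reduction by a phosphine copper hydride should deliver hydride to C1, the unsubstituted β-carbon of the disubstituted enone, rather than to the fully substituted ring-fusion carbon C5, leaves the isolated vinyl group alone and creates no stereocentre.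

Step 11
Reactants: 15 methyl (4aS,5S,6S)-6-(tert-butyldimethylsilyloxy)-5-ethenyl-4a-methyl-2-oxo-2,3,4,4a,5,6,7,8-octahydronaphthalene-1-carboxylate
Product: 17 methyl (1S,4aR,5S,6S,8aS)-6-(tert-butyldimethylsilyloxy)-5-ethenyl-1,4a-dimethyl-2-oxodecahydronaphthalene-1-carboxylate, via lithium β-keto ester enolate 16 (not isolated)
Conditions: Li (2.2 equiv), NH3 (l)/THF, t-BuOH (1.0 equiv), −78 °C; isoprene; then MeI (excess), −78 → −33 °C
Reagents that add atoms: iodomethane, CI
Why: Dissolving-metal reductive alkylation (Birch-type enone reduction with enolate trapping) gives the trans-fused enolate by axial protonation at C5 anti to the C10 methyl (H-5 β), and MeI then attacks C4 from the face opposite the axial C10 methyl, so that C18 is equatorial (β) and the ester axial (α) as C19 requires.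

Step 12
Reactants: 17 methyl (1S,4aR,5S,6S,8aS)-6-(tert-butyldimethylsilyloxy)-5-ethenyl-1,4a-dimethyl-2-oxodecahydronaphthalene-1-carboxylate
Product: 18 (1R,2R,4aR,5S,6S,8aS)-6-(tert-butyldimethylsilyloxy)-5-ethenyl-1-(hydroxymethyl)-1,4a-dimethyldecahydronaphthalen-2-ol
Conditions: LiAlH4, THF, 0 °C → rt
Reagents that add atoms: none
Why: Hydride reduction of ketone and ester in which axial delivery to the C3 carbonyl from the β face, away from the axial C4 and C10 substituents, should give the equatorial 3α-alcohol while the neopentyl ester becomes C19–OH.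

Step 13
Reactants: 18 (1R,2R,4aR,5S,6S,8aS)-6-(tert-butyldimethylsilyloxy)-5-ethenyl-1-(hydroxymethyl)-1,4a-dimethyldecahydronaphthalen-2-ol
Product: 19 3α,19-O-isopropylidene acetal of 18 (8β-silyloxy, 9α-vinyl)
Conditions: 2,2-dimethoxypropane, PPTS (cat.), CH2Cl2, rt
Reagents that add atoms: 2,2-dimethoxypropane, COC(C)(C)OC
Why: Transacetalization closes the six-membered acetonide on the 1,3-diol, a mildly acid-labile protecting group that is kept to the last step.

Step 14
Reactants: 19 3α,19-O-isopropylidene acetal of 18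
Product: 21 C12 primary alcohol (C9–CH2CH2OH; 8β-silyloxy, 3α,19-acetonide), via B-alkyl-9-borabicyclononane 20 (not isolated)
Conditions: 9-BBN, THF, rt → 60 °C; then NaOH, H2O2, 0 °C → rt
Reagents that add atoms: hydrogen peroxide, OO
Why: Anti-Markovnikov hydroboration–oxidation of the only alkene present places the oxygen on the terminal carbon C12.

Step 15
Reactants: 21 C12 primary alcohol
Product: 22 C12 4-methoxybenzyl ether of 21
Conditions: NaH, 4-methoxybenzyl chloride, Bu4NI (cat.), DMF, 0 °C → rt
Reagents that add atoms: 4-methoxybenzyl chloride, COc1ccc(CCl)cc1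
Why: Williamson etherification gives an ether that survives fluoride, oxidation and ylide and is later cleaved oxidatively without touching the acetonide.

Step 16
Reactants: 22 C12 4-methoxybenzyl ether of 21
Product: 23 C8 β-alcohol (12-O-PMB, 3α,19-acetonide)
Conditions: Bu4NF, THF, rt → 50 °C
Reagents that add atoms: none
Why: Fluoride-mediated desilylation frees the hindered secondary C8 hydroxyl.

Step 17
Reactants: 23 C8 β-alcohol
Product: 24 C8 ketone (12-O-PMB, 3α,19-acetonide)
Conditions: Dess–Martin periodinane, NaHCO3, CH2Cl2, rt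
Reagents that add atoms: none
Why: Dess–Martin oxidation under buffered conditions gives the ketone without epimerizing C9, whose side chain is in any case in the equatorial, thermodynamically preferred position.

Step 18
Reactants: 24 C8 ketone
Product: 25 8(17)-exocyclic methylene compound (12-O-PMB, 3α,19-acetonide)
Conditions: Ph3PCH3Br, KOt-Bu, toluene, rt → 80 °C
Reagents that add atoms: methyltriphenylphosphonium bromide, C[P+](c1ccccc1)(c1ccccc1)c1ccccc1.[Br-]
Why: Wittig methylenation of the hindered C8 ketone installs C17, and any reversible enolization towards C9 returns the equatorial side chain.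

Step 19
Reactants: 25 8(17)-exocyclic methylene compound
Product: 26 C12 primary alcohol with the 8(17)-methylene group (3α,19-acetonide)
Conditions: DDQ, CH2Cl2/pH 7 buffer, 0 °C → rt
Reagents that add atoms: none
Why: Oxidative cleavage of the PMB ether (hydride abstraction at the electron-rich benzylic position, then hydrolysis) should leave the acetonide and the 1,1-disubstituted alkene untouched under buffered conditions.

Step 20
Reactants: 26 C12 primary alcohol with the 8(17)-methylene group
Product: 27 C12 aldehyde (C9–CH2CHO; 8(17)-ene, 3α,19-acetonide)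
Conditions: Dess–Martin periodinane, NaHCO3, CH2Cl2, 0 °C → rt
Reagents that add atoms: none
Why: Buffered Dess–Martin oxidation gives the aldehyde without acid that could trigger a carbonyl-ene reaction with the C8(17) alkene.

Step 21
Reactants: 28 (S)-4-hydroxydihydrofuran-2(3H)-one
Product: 29 (S)-4-(tert-butyldimethylsilyloxy)dihydrofuran-2(3H)-one
Conditions: TBSCl, imidazole, DMF, rt
Reagents that add atoms: tert-butyldimethylsilyl chloride, CC(C)(C)[Si](C)(C)Cl
Why: Silylation makes the C14 oxygen a poor leaving group and distinguishes it from the C12 oxygen created in the next step, while C14 (S) comes unchanged from the chiral pool.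

Step 22
Reactants: 27 C12 aldehyde; 29 (S)-4-(tert-butyldimethylsilyloxy)dihydrofuran-2(3H)-one
Product: 31 aldol adduct (12-hydroxy, 13-H cis to the 14-silyloxy group, epimers at C12; 3α,19-acetonide), via lactone lithium enolate 30 (not isolated)
Conditions: LiN(i-Pr)2, THF, −78 °C; then 27, −78 °C; AcOH, −78 °C
Reagents that add atoms: none
Why: Directed aldol addition of the lactone lithium enolate, which at −78 °C should be trapped by the aldehyde faster than it loses the β-silyloxy group; C13 forms anti to that group and C12 as a mixture, both centres being planarized or removed in the next step.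

Step 23
Reactants: 31 aldol adduct
Product: 33 3,19-O-isopropylidene-14-O-(tert-butyldimethylsilyl)andrographolide, via C12 mesylate 32 (not isolated)
Conditions: MsCl, Et3N, CH2Cl2, 0 °C; then DBU, 0 °C → rt
Reagents that add atoms: none
Why: Mesylation and E1cB elimination through the lactone enolate expel the mesylate rather than the silyloxy group and should give the (E)-alkylidene lactone (H-12 syn to the carbonyl) as the thermodynamically preferred isomer.

Step 24
Reactants: 33 3,19-O-isopropylidene-14-O-(tert-butyldimethylsilyl)andrographolide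
Product: 34 andrographolide
Conditions: HF (48% aq.), MeCN, 0 °C → rt
Reagents that add atoms: none
Why: Dilute aqueous HF cleaves the silyl ether and hydrolyses the acetonide in one operation and should be mild enough for the allylic C14 alcohol, the exocyclic alkene and the lactone.

Compound list
1 | methyl 2-hydroxy-6-methylbenzoate | COC(=O)c1c(C)cccc1O | starting material
2 | methyl 3-bromo-6-hydroxy-2-methylbenzoate | COC(=O)c1c(O)ccc(Br)c1C | intermediate
3 | methyl 6-hydroxy-2,3-dimethylbenzoate | COC(=O)c1c(O)ccc(C)c1C | intermediate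
4 | methyl 2,3-dimethyl-6-(prop-2-en-1-yloxy)benzoate | COC(=O)c1c(OCC=C)ccc(C)c1C | intermediate
5 | (S)-epichlorohydrin, (2S)-2-(chloromethyl)oxirane | ClC[C@@H]1CO1 | starting material
6 | benzylic lithium species of 4, [2-(methoxycarbonyl)-6-methyl-3-(prop-2-en-1-yloxy)phenyl]methyllithium | [Li]Cc1c(C)ccc(OCC=C)c1C(=O)OC | intermediate
7 | methyl 2-[(3S)-4-chloro-3-hydroxybutyl]-3-methyl-6-(prop-2-en-1-yloxy)benzoate | COC(=O)c1c(OCC=C)ccc(C)c1CC[C@H](O)CCl | intermediate
8 | methyl 3-methyl-2-{2-[(2S)-oxiran-2-yl]ethyl}-6-(prop-2-en-1-yloxy)benzoate | COC(=O)c1c(OCC=C)ccc(C)c1CC[C@H]1CO1 | intermediate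
9 | methyl 2-[(3S)-3-hydroxypent-4-en-1-yl]-3-methyl-6-(prop-2-en-1-yloxy)benzoate | COC(=O)c1c(OCC=C)ccc(C)c1CC[C@H](O)C=C | intermediate
10 | methyl 2-[(3S)-3-(tert-butyldimethylsilyloxy)pent-4-en-1-yl]-3-methyl-6-(prop-2-en-1-yloxy)benzoate | COC(=O)c1c(OCC=C)ccc(C)c1CC[C@H](O[Si](C)(C)C(C)(C)C)C=C | intermediate
11 | methyl 2-[(3S)-3-(tert-butyldimethylsilyloxy)pent-4-en-1-yl]-6-hydroxy-3-methylbenzoate | COC(=O)c1c(O)ccc(C)c1CC[C@H](O[Si](C)(C)C(C)(C)C)C=C | intermediate
12 | allyl methyl carbonate | C=CCOC(=O)OC | starting material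
13 | methyl 2-[(3S,4E)-3-(tert-butyldimethylsilyloxy)-6-(methoxycarbonyloxy)hex-4-en-1-yl]-6-hydroxy-3-methylbenzoate (key-step precursor) | COC(=O)c1c(O)ccc(C)c1CC[C@H](O[Si](C)(C)C(C)(C)C)/C=C/COC(=O)OC | intermediate
14 | methyl (4aS,5S,6S)-6-(tert-butyldimethylsilyloxy)-5-ethenyl-4a-methyl-2-oxo-2,4a,5,6,7,8-hexahydronaphthalene-1-carboxylate (cross-conjugated dienone; C10 methyl α, C9 vinyl α, C8 silyloxy β) | CC(C)(C)[Si](C)(C)O[C@H]1CCC2=C(C(=O)OC)C(=O)C=C[C@@]2(C)[C@@H]1C=C | intermediate
15 | methyl (4aS,5S,6S)-6-(tert-butyldimethylsilyloxy)-5-ethenyl-4a-methyl-2-oxo-2,3,4,4a,5,6,7,8-octahydronaphthalene-1-carboxylate | CC(C)(C)[Si](C)(C)O[C@H]1CCC2=C(C(=O)OC)C(=O)CC[C@@]2(C)[C@@H]1C=C | intermediate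
16 | lithium enolate of the trans-fused β-keto ester (O3–Li, C3=C4, H-5 β) | CC(C)(C)[Si](C)(C)O[C@H]1CC[C@@H]2C(C(=O)OC)=C(O[Li])CC[C@@]2(C)[C@@H]1C=C | intermediate
17 | methyl (1S,4aR,5S,6S,8aS)-6-(tert-butyldimethylsilyloxy)-5-ethenyl-1,4a-dimethyl-2-oxodecahydronaphthalene-1-carboxylate (C18 β, ester α, H-5 β) | CC(C)(C)[Si](C)(C)O[C@H]1CC[C@@H]2[C@](C)(C(=O)OC)C(=O)CC[C@@]2(C)[C@@H]1C=C | intermediate
18 | (1R,2R,4aR,5S,6S,8aS)-6-(tert-butyldimethylsilyloxy)-5-ethenyl-1-(hydroxymethyl)-1,4a-dimethyldecahydronaphthalen-2-ol (3α,19-diol) | CC(C)(C)[Si](C)(C)O[C@H]1CC[C@@H]2[C@](C)(CO)[C@H](O)CC[C@@]2(C)[C@@H]1C=C | intermediate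
19 | 3α,19-O-isopropylidene acetal of 18 (8β-silyloxy, 9α-vinyl) | CC(C)(C)[Si](C)(C)O[C@H]1CC[C@@H]2[C@]3(C)COC(C)(C)O[C@@H]3CC[C@@]2(C)[C@@H]1C=C | intermediate
20 | B-alkyl-9-borabicyclo[3.3.1]nonane from 19 (boron on C12) | CC(C)(C)[Si](C)(C)O[C@H]1CC[C@@H]2[C@]3(C)COC(C)(C)O[C@@H]3CC[C@@]2(C)[C@@H]1CCB1C2CCCC1CCC2 | intermediate
21 | C12 primary alcohol (C9–CH2CH2OH; 8β-silyloxy, 3α,19-acetonide) | CC(C)(C)[Si](C)(C)O[C@H]1CC[C@@H]2[C@]3(C)COC(C)(C)O[C@@H]3CC[C@@]2(C)[C@@H]1CCO | intermediate
22 | C12 4-methoxybenzyl ether of 21 | CC(C)(C)[Si](C)(C)O[C@H]1CC[C@@H]2[C@]3(C)COC(C)(C)O[C@@H]3CC[C@@]2(C)[C@@H]1CCOCc1ccc(OC)cc1 | intermediate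
23 | C8 β-alcohol (12-O-PMB, 3α,19-acetonide) | O[C@H]1CC[C@@H]2[C@]3(C)COC(C)(C)O[C@@H]3CC[C@@]2(C)[C@@H]1CCOCc1ccc(OC)cc1 | intermediate
24 | C8 ketone (12-O-PMB, 3α,19-acetonide) | O=C1CC[C@@H]2[C@]3(C)COC(C)(C)O[C@@H]3CC[C@@]2(C)[C@@H]1CCOCc1ccc(OC)cc1 | intermediate
25 | 8(17)-exocyclic methylene compound (12-O-PMB, 3α,19-acetonide) | C=C1CC[C@@H]2[C@]3(C)COC(C)(C)O[C@@H]3CC[C@@]2(C)[C@@H]1CCOCc1ccc(OC)cc1 | intermediate
26 | C12 primary alcohol with 8(17)-methylene group (3α,19-acetonide) | C=C1CC[C@@H]2[C@]3(C)COC(C)(C)O[C@@H]3CC[C@@]2(C)[C@@H]1CCO | intermediate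
27 | C12 aldehyde (C9–CH2CHO; 8(17)-ene, 3α,19-acetonide) | C=C1CC[C@@H]2[C@]3(C)COC(C)(C)O[C@@H]3CC[C@@]2(C)[C@@H]1CC=O | intermediate
28 | (S)-4-hydroxydihydrofuran-2(3H)-one, (S)-3-hydroxy-γ-butyrolactone | O=C1OC[C@@H](O)C1 | starting material
29 | (S)-4-(tert-butyldimethylsilyloxy)dihydrofuran-2(3H)-one | O=C1OC[C@@H](O[Si](C)(C)C(C)(C)C)C1 | intermediate
30 | lithium enolate of 29 | [Li]OC1=C[C@H](O[Si](C)(C)C(C)(C)C)CO1 | intermediate
31 | aldol adduct (12-hydroxy, epimers at C12; 13-H cis to the 14-silyloxy group; 3α,19-acetonide) | C=C1CC[C@@H]2[C@]3(C)COC(C)(C)O[C@@H]3CC[C@@]2(C)[C@@H]1CC(O)[C@@H]1C(=O)OC[C@H]1O[Si](C)(C)C(C)(C)C | intermediate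
32 | C12 methanesulfonate of 31 | C=C1CC[C@@H]2[C@]3(C)COC(C)(C)O[C@@H]3CC[C@@]2(C)[C@@H]1CC(OS(C)(=O)=O)[C@@H]1C(=O)OC[C@H]1O[Si](C)(C)C(C)(C)C | intermediate
33 | 3,19-O-isopropylidene-14-O-(tert-butyldimethylsilyl)andrographolide (12E, 14S) | C=C1CC[C@@H]2[C@]3(C)COC(C)(C)O[C@@H]3CC[C@@]2(C)[C@@H]1C/C=C1/C(=O)OC[C@H]1O[Si](C)(C)C(C)(C)C | intermediate
34 | andrographolide, (3E,4S)-3-{2-[(1R,4aS,5R,6R,8aS)-6-hydroxy-5-(hydroxymethyl)-5,8a-dimethyl-2-methylidenedecahydronaphthalen-1-yl]ethylidene}-4-hydroxyoxolan-2-one | C=C1CC[C@@H]2[C@](C)(CO)[C@H](O)CC[C@@]2(C)[C@@H]1C/C=C1/C(=O)OC[C@H]1O | target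

Total step count: 24. Longest linear sequence: 23 steps (steps 1–20 and 22–24; step 21 prepares the lactone partner).

Steps most likely to fail

Step 9 (key step). Bond formation may occur at the ester-bearing ortho carbon C4 instead of C10, the C10 configuration may be poorly controlled if the congested allyl unit reacts through a non-chair arrangement, and slow ionization next to the silyloxy group may let intermolecular O-allylation compete. The fallback sets out from 11 and comes back at 14, and it reverses the polarity of the same C9–C10 bond formation. Cross-metathesis of 11 with allyltrimethylsilane, using RuCl2(H2IMes)(=CH-C6H4-2-O-i-Pr), gives methyl 2-[(3S,4E)-3-(tert-butyldimethylsilyloxy)-6-(trimethylsilyl)hex-4-en-1-yl]-6-hydroxy-3-methylbenzoate F1. Oxidation of the phenol with PhI(OAc)2 in (CF3)2CHOH at −20 °C makes ring A the electrophile. The allylsilane then attacks the para carbon, the usual site for carbon nucleophiles in oxidative phenol dearomatization, with loss of silicon. This forms C9–C10 and the C11=C12 vinyl group and gives 14, with the C8 centre and the chair-like closure as control elements.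

Step 10. Hydride may be delivered to the ester-activated C5 instead of C1, or both enone double bonds may be reduced, which would leave C5 without stereocontrol. The fallback sets out from 14 and comes back at 17, and it lets electronic rather than steric differences distinguish the two double bonds. Li/NH3 reduction of 14 with one equivalent of t-BuOH should reduce the doubly activated C4=C5 bond first. Trapping the enolate with MeI gives the 1,2-didehydro analogue of 17 (C1=C2 enone, C4 methyl β, ester α, H-5 β) F2. Its single enone double bond is then reduced with [(Ph3P)CuH]6 to give 17.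

Step 22. The C14 oxygen may be lost by β-elimination from the lactone enolate before it adds to the aldehyde, and the elimination that follows may give the wrong alkene geometry. The fallback sets out from 26 and comes back at 34, and it replaces aldol condensation by alkylation and selenoxide elimination. Alcohol 26 is converted with I2, PPh3 and imidazole into the C12 iodide F3. Alkylation of the dianion of unprotected lactone 28 (two equivalents of LiN(i-Pr)2, THF/DMPU), in which the C14 oxygen is an alkoxide and cannot leave, gives the trans-2-alkyl-3-hydroxy lactone F4. A second dianion formation and trapping with PhSeBr gives the α-phenylselanyl lactone F5. Oxidation with H2O2 and syn-elimination of the selenoxide, which avoids the carbinol carbon C14 and therefore goes towards C12, gives andrographolide 3,19-acetonide F6. Aqueous AcOH then removes the acetonide to give 34.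

Further compounds
F1 | step 9 | methyl 2-[(3S,4E)-3-(tert-butyldimethylsilyloxy)-6-(trimethylsilyl)hex-4-en-1-yl]-6-hydroxy-3-methylbenzoate | COC(=O)c1c(O)ccc(C)c1CC[C@H](O[Si](C)(C)C(C)(C)C)/C=C/C[Si](C)(C)C
F2 | step 10 | 1,2-didehydro analogue of 17 (C1=C2 enone) | CC(C)(C)[Si](C)(C)O[C@H]1CC[C@@H]2[C@](C)(C(=O)OC)C(=O)C=C[C@@]2(C)[C@@H]1C=C
F3 | step 22 | C12 iodide from 26 (8(17)-ene, 3α,19-acetonide) | C=C1CC[C@@H]2[C@]3(C)COC(C)(C)O[C@@H]3CC[C@@]2(C)[C@@H]1CCI
F4 | step 22 | trans-2-alkyl-3-hydroxy lactone (12,13-dihydro-13-H compound, 14S, free 14-OH, 3α,19-acetonide) | C=C1CC[C@@H]2[C@]3(C)COC(C)(C)O[C@@H]3CC[C@@]2(C)[C@@H]1CC[C@@H]1C(=O)OC[C@H]1O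
F5 | step 22 | α-phenylselanyl lactone (selenium trans to the 14-hydroxyl) | C=C1CC[C@@H]2[C@]3(C)COC(C)(C)O[C@@H]3CC[C@@]2(C)[C@@H]1CC[C@@]1([Se]c2ccccc2)C(=O)OC[C@H]1O
F6 | step 22 | andrographolide 3,19-acetonide | C=C1CC[C@@H]2[C@]3(C)COC(C)(C)O[C@@H]3CC[C@@]2(C)[C@@H]1C/C=C1/C(=O)OC[C@H]1O
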